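Ring A (C4a, C5, C6, C7, C8, C8a) is fused to ring C along C4a–C8a. In a 2,3-dihydro-4H-pyran-4-one this bond is an enol-ether C=C and can act as the vinyl arm of a vinylketene, so ring A can be grown on a finished, chiral ring C.
Retrosynthesis: once two silyl ethers are removed, ring A is cut at C5–C6, C7–C8 and C4a–C5 (plus C8–C8a, made by a Wolff shift). This gives a 6-(2-diazopropanoyl)pyranone and a prenyl-substituted siloxyalkyne.
The diazo ketone is cut to diazoethane and the pyranone-6-carboxylic acid. Ring C is cut at O1–C8a and C4a–C8a to dimethyl oxalate and a β-silyloxy methyl ketone, and that ketone is cut at C2–C3 to an allyl metal and 4-hydroxybenzaldehyde.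
Forward order: C2–C3, then C4a–C8a, then ring C (O1–C8a), then ring A in one operation, then desilylation.
C2 is the only stereocentre and comes from a catalytic asymmetric allylation. Its C–O bond is never broken afterwards, and the main route keeps strong base away from the closed ring C.
Key step: step 11

Assumption: atoms are labelled in flavanone numbering (O1, C2, C3, C4, C4a, C5 to C8, C8a) even in monocyclic precursors, and the open-chain 2,4-dioxo esters are drawn as diketo tautomers although they should be largely enolised.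

Step 1
Reactants: 1 4-hydroxybenzaldehyde
Product: 2 4-(triisopropylsilyloxy)benzaldehyde
Conditions: TIPSCl, imidazole, DMF, rt
Reagents that add atoms: chlorotriisopropylsilane (TIPSCl), CC(C)[Si](Cl)(C(C)C)C(C)C
Why: Imidazole-promoted O-silylation of a phenol is routine, and the bulky aryl silyl ether should survive the Lewis-acid, enolate and mild-acid steps ahead and fall to fluoride at the end.

Step 2
Reactants: 2 4-(triisopropylsilyloxy)benzaldehyde; 3 allyltributylstannane
Product: 4 (1S)-1-[4-(triisopropylsilyloxy)phenyl]but-3-en-1-ol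
Conditions: (S)-BINOL (20 mol %), Ti(OiPr)4 (10 mol %), 4 Å MS, CH2Cl2, −20 °C; aq. NaHCO3
Reagents that add atoms: none
Why: In this Keck asymmetric allylation the Lewis acid formed from (S)-BINOL and Ti(OiPr)4 binds the aldehyde and leaves its Si face open to the stannane, so the C2–C3 bond forms and the carbinol carbon (the future C2) is set as S.

Step 3
Reactants: 4 (1S)-1-[4-(triisopropylsilyloxy)phenyl]but-3-en-1-ol
Product: 5 triethyl({(1S)-1-[4-(triisopropylsilyloxy)phenyl]but-3-en-1-yl}oxy)silane
Conditions: TESCl, imidazole, CH2Cl2, 0 °C to rt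
Reagents that add atoms: chlorotriethylsilane (TESCl), CC[Si](Cl)(CC)CC
Why: This is a routine silylation of a secondary alcohol, and TES is chosen because mild acid will later remove it while the aryl TIPS ether stays.

Step 4
Reactants: 5 triethyl({(1S)-1-[4-(triisopropylsilyloxy)phenyl]but-3-en-1-yl}oxy)silane
Product: 6 (4S)-4-(triethylsilyloxy)-4-[4-(triisopropylsilyloxy)phenyl]butan-2-one
Conditions: PdCl2 (10 mol %), Cu(OAc)2·H2O (20 mol %), O2 (1 atm), DMA–H2O 7:1, rt
Reagents that add atoms: water, O
Why: In the Tsuji–Wacker oxidation, Markovnikov attack of water on the palladium-bound terminal alkene gives the methyl ketone, and the acetate-buffered copper co-oxidant keeps the medium mild enough for both silyl ethers.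

Step 5
Reactants: 6 (4S)-4-(triethylsilyloxy)-4-[4-(triisopropylsilyloxy)phenyl]butan-2-one; 7 dimethyl oxalate
Product: 8 methyl (6S)-2,4-dioxo-6-(triethylsilyloxy)-6-[4-(triisopropylsilyloxy)phenyl]hexanoate
Conditions: LiN(SiMe3)2 (2.1 equiv), THF, −78 °C; 7, −78 to 0 °C; AcOH
Reagents that add atoms: none
Why: In this crossed Claisen condensation the amide base deprotonates the unhindered methyl group under kinetic control, the non-enolisable oxalate acylates that enolate (C4a–C8a bond), and the second equivalent of base holds the product as its stabilised enolate so that β-elimination of the silyloxy group is not expected.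

Step 6
Reactants: 8 methyl (6S)-2,4-dioxo-6-(triethylsilyloxy)-6-[4-(triisopropylsilyloxy)phenyl]hexanoate
Product: 11 methyl (2S)-4-oxo-2-[4-(triisopropylsilyloxy)phenyl]-3,4-dihydro-2H-pyran-6-carboxylate, via hydroxy diketo ester 9 (not isolated), via cyclic hemiketal 10 (not isolated)
Conditions: camphor-10-sulfonic acid (10 mol %), MeOH (5 equiv), CH2Cl2, 0 °C to rt
Reagents that add atoms: none
Why: Acid-catalysed methanolysis of the TES ether frees the hydroxyl, which adds 6-exo-trig to the very electrophilic α-keto ester carbonyl (O1–C8a, ring C) and loses water to the vinylogous ester, the usual cyclodehydration of δ-hydroxy-1,3-diketones to 2,3-dihydro-4H-pyran-4-ones, and C2 keeps its configuration because its C–O bond is not touched.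

Step 7
Reactants: 11 methyl (2S)-4-oxo-2-[4-(triisopropylsilyloxy)phenyl]-3,4-dihydro-2H-pyran-6-carboxylate
Product: 12 (2S)-4-oxo-2-[4-(triisopropylsilyloxy)phenyl]-3,4-dihydro-2H-pyran-6-carboxylic acid
Conditions: Me3SnOH (4 equiv), ClCH2CH2Cl, 60 °C; 0.5 M HCl wash
Reagents that add atoms: trimethyltin hydroxide, C[Sn](C)(C)O
Why: Trimethyltin hydroxide cleaves methyl esters under nearly neutral conditions and is used where hydroxide would cause β-elimination, so it should avoid retro-oxa-Michael opening of ring C and the loss of C2 integrity that would follow.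

Step 8
Reactants: 13 N-ethyl-N-nitrosourea
Product: 14 diazoethane (ethereal solution)
Conditions: KOH (40 % aq.), Et2O, −10 to 0 °C; ether layer dried over KOH pellets
Reagents that add atoms: none
Why: Base-induced fragmentation of an N-alkyl-N-nitrosourea is the standard laboratory source of ethereal diazoalkanes.

Step 9
Reactants: 12 (2S)-4-oxo-2-[4-(triisopropylsilyloxy)phenyl]-3,4-dihydro-2H-pyran-6-carboxylic acid; 14 diazoethane
Product: 16 (2S)-6-(2-diazopropanoyl)-2-[4-(triisopropylsilyloxy)phenyl]-2,3-dihydro-4H-pyran-4-one, via acid chloride 15 (not isolated)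
Conditions: Me2C=C(Cl)NMe2, CH2Cl2, 0 °C; then 14 (1.2 equiv), Et3N, Et2O–CH2Cl2, −78 to −20 °C
Reagents that add atoms: none
Why: The α-chloroenamine forms the acid chloride without free HCl, diazoethane is then C-acylated as in the first stage of the Arndt–Eistert sequence, and triethylamine takes up HCl (Newman–Beal modification) so that hardly any excess of the dipole meets the ring C alkene.

Step 10
Reactants: 17 ethyl 4-methylpent-3-enoate
Product: 20 triisopropyl[(5-methylhex-4-en-1-yn-1-yl)oxy]silane, via dibromo enolate 18 (not isolated), via lithium ynolate 19 (not isolated)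
Conditions: CH2Br2, lithium 2,2,6,6-tetramethylpiperidide, THF, −78 °C; n-BuLi, −78 °C to rt; TIPSCl, −78 to 0 °C
Reagents that add atoms: dibromomethane, BrCBr; chlorotriisopropylsilane (TIPSCl), CC(C)[Si](Cl)(C(C)C)C(C)C
Why: In the Kowalski ynolate synthesis dibromomethyllithium adds to the ester, bromine–lithium exchange on the dibromo enolate triggers a carbenoid 1,2-shift of the prenyl group to give the ynolate, and the bulky silyl chloride traps it on oxygen rather than on carbon.

Step 11
Reactants: 16 (2S)-6-(2-diazopropanoyl)-2-[4-(triisopropylsilyloxy)phenyl]-2,3-dihydro-4H-pyran-4-one; 20 triisopropyl[(5-methylhex-4-en-1-yn-1-yl)oxy]silane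
Product: 25 (2S)-5-hydroxy-8-methyl-6-(3-methylbut-2-en-1-yl)-7-(triisopropylsilyloxy)-2-[4-(triisopropylsilyloxy)phenyl]chroman-4-one, via pyranonyl methyl ketene 21 (not isolated), via vinylcyclobutenone 22 (not isolated), via dienylketene 23 (not isolated), via cyclohexadienone 24 (not isolated)
Conditions: 20 (1.5 equiv), ClCH2CH2Cl, hν (440 nm LED), 20 °C, argon; then 80 °C
Reagents that add atoms: none
Why: Proposed new method: excitation of the diazo ketone in its long-wavelength band expels N2 and shifts the pyranonyl carbon C8a onto the diazo carbon (Wolff rearrangement, C8–C8a), which gives ketene 21 whose vinyl arm is the C4a=C8a enol-ether bond of ring C; the prenyl-bearing carbon of 20, the nucleophilic end of the ynol ether, then attacks the ketene carbonyl carbon and the (2+2) adduct 22 carries the new C5–C6 and C7–C8 bonds. At 80 °C 22 opens in a reversible conrotatory four-electron process that breaks C5–C8, and since only the isomer of 23 with ketene and pyranonyl cis can react further, the other isomer drains back through 22. Ring A closes by a disrotatory six-electron electrocyclisation that joins the ketene carbon C5 to C4a, and dienone 24, a cyclic 1,3-diketone, enolises at once to the hydrogen-bonded 5-phenol 25. The closest known reaction type is the Danheiser benzannulation of cycloalkenyl and heteroaryl diazomethyl ketones with siloxyalkynes; not yet shown are a β-alkoxy enone as vinyl arm, a methyl group on the diazo carbon and a fully substituted arene as product, and the case for success is that C4a is the nucleophilic carbon of a vinylogous ester and is therefore matched to the electrophilic ketene carbon in the closure. No lasting stereocentre is formed (the quaternary carbon of 22 and C4a–H of 24 are erased by ring opening and enolisation), and C2 is a spectator because the medium is neutral and free of base. The selectivity required is the orientation of the (2+2) step, which the polarisation of the siloxyalkyne secures so that prenyl ends on C6 and silyloxy on C7 while methyl on C8 comes with the diazo carbon, and visible light is used so that the enone and arene chromophores stay dark and enone–alkyne photocycloaddition is avoided.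

Step 12
Reactants: 25 (2S)-5-hydroxy-8-methyl-6-(3-methylbut-2-en-1-yl)-7-(triisopropylsilyloxy)-2-[4-(triisopropylsilyloxy)phenyl]chroman-4-one
Product: 26 (2S)-5,7-dihydroxy-2-(4-hydroxyphenyl)-8-methyl-6-(3-methylbut-2-en-1-yl)chroman-4-one (5,7,4'-trihydroxy-8-methyl-6-prenylflavanone)
Conditions: Bu4NF, AcOH (1:1), THF, 0 °C
Reagents that add atoms: none
Why: Fluoride cleaves both aryl silyl ethers, and acetic acid protonates the phenoxides as they form so that the flavanone does not open to the chalcone, C2 stays S, and the prenyl group sees no strong acid.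

Compound list
1 | 4-hydroxybenzaldehyde | O=Cc1ccc(O)cc1 | starting material
2 | 4-(triisopropylsilyloxy)benzaldehyde | O=Cc1ccc(O[Si](C(C)C)(C(C)C)C(C)C)cc1 | intermediate
3 | allyltributylstannane | C=CC[Sn](CCCC)(CCCC)CCCC | starting material
4 | (1S)-1-[4-(triisopropylsilyloxy)phenyl]but-3-en-1-ol | C=CC[C@H](O)c1ccc(O[Si](C(C)C)(C(C)C)C(C)C)cc1 | intermediate
5 | triethyl({(1S)-1-[4-(triisopropylsilyloxy)phenyl]but-3-en-1-yl}oxy)silane | C=CC[C@H](O[Si](CC)(CC)CC)c1ccc(O[Si](C(C)C)(C(C)C)C(C)C)cc1 | intermediate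
6 | (4S)-4-(triethylsilyloxy)-4-[4-(triisopropylsilyloxy)phenyl]butan-2-one | CC(=O)C[C@H](O[Si](CC)(CC)CC)c1ccc(O[Si](C(C)C)(C(C)C)C(C)C)cc1 | intermediate
7 | dimethyl oxalate | COC(=O)C(=O)OC | starting material
8 | methyl (6S)-2,4-dioxo-6-(triethylsilyloxy)-6-[4-(triisopropylsilyloxy)phenyl]hexanoate | COC(=O)C(=O)CC(=O)C[C@H](O[Si](CC)(CC)CC)c1ccc(O[Si](C(C)C)(C(C)C)C(C)C)cc1 | intermediate
9 | methyl (6S)-6-hydroxy-2,4-dioxo-6-[4-(triisopropylsilyloxy)phenyl]hexanoate | COC(=O)C(=O)CC(=O)C[C@H](O)c1ccc(O[Si](C(C)C)(C(C)C)C(C)C)cc1 | intermediate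
10 | methyl (6S)-2-hydroxy-4-oxo-6-[4-(triisopropylsilyloxy)phenyl]tetrahydro-2H-pyran-2-carboxylate (either epimer at the hemiketal carbon) | COC(=O)C1(O)CC(=O)C[C@@H](c2ccc(O[Si](C(C)C)(C(C)C)C(C)C)cc2)O1 | intermediate
11 | methyl (2S)-4-oxo-2-[4-(triisopropylsilyloxy)phenyl]-3,4-dihydro-2H-pyran-6-carboxylate | COC(=O)C1=CC(=O)C[C@@H](c2ccc(O[Si](C(C)C)(C(C)C)C(C)C)cc2)O1 | intermediate
12 | (2S)-4-oxo-2-[4-(triisopropylsilyloxy)phenyl]-3,4-dihydro-2H-pyran-6-carboxylic acid | OC(=O)C1=CC(=O)C[C@@H](c2ccc(O[Si](C(C)C)(C(C)C)C(C)C)cc2)O1 | intermediate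
13 | N-ethyl-N-nitrosourea | CCN(N=O)C(N)=O | starting material
14 | diazoethane | CC=[N+]=[N-] | intermediate
15 | (2S)-4-oxo-2-[4-(triisopropylsilyloxy)phenyl]-3,4-dihydro-2H-pyran-6-carbonyl chloride | ClC(=O)C1=CC(=O)C[C@@H](c2ccc(O[Si](C(C)C)(C(C)C)C(C)C)cc2)O1 | intermediate
16 | (2S)-6-(2-diazopropanoyl)-2-[4-(triisopropylsilyloxy)phenyl]-2,3-dihydro-4H-pyran-4-one | CC(=[N+]=[N-])C(=O)C1=CC(=O)C[C@@H](c2ccc(O[Si](C(C)C)(C(C)C)C(C)C)cc2)O1 | intermediate
17 | ethyl 4-methylpent-3-enoate | CCOC(=O)CC=C(C)C | starting material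
18 | lithium 1,1-dibromo-5-methylhexa-1,4-dien-2-olate | [Li+].[O-]C(CC=C(C)C)=C(Br)Br | intermediate
19 | lithium 5-methylhex-4-en-1-yn-1-olate | [Li+].[O-]C#CCC=C(C)C | intermediate
20 | triisopropyl[(5-methylhex-4-en-1-yn-1-yl)oxy]silane | CC(C)=CCC#CO[Si](C(C)C)(C(C)C)C(C)C | intermediate
21 | 2-{(2S)-4-oxo-2-[4-(triisopropylsilyloxy)phenyl]-3,4-dihydro-2H-pyran-6-yl}prop-1-en-1-one | CC(=C=O)C1=CC(=O)C[C@@H](c2ccc(O[Si](C(C)C)(C(C)C)C(C)C)cc2)O1 | intermediate
22 | 4-methyl-2-(3-methylbut-2-en-1-yl)-4-{(2S)-4-oxo-2-[4-(triisopropylsilyloxy)phenyl]-3,4-dihydro-2H-pyran-6-yl}-3-(triisopropylsilyloxy)cyclobut-2-en-1-one (either epimer at the quaternary carbon) | CC(C)=CCC1=C(O[Si](C(C)C)(C(C)C)C(C)C)C(C)(C1=O)C2=CC(=O)C[C@@H](c3ccc(O[Si](C(C)C)(C(C)C)C(C)C)cc3)O2 | intermediate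
23 | (E)-dienylketene O=C=C(prenyl)–C(OTIPS)=C(CH3)–(pyranon-6-yl), ketene and pyranonyl cis, (2S) in the pyranone | CC(C)=CCC(=C=O)/C(O[Si](C(C)C)(C(C)C)C(C)C)=C(C)\C1=CC(=O)C[C@@H](c2ccc(O[Si](C(C)C)(C(C)C)C(C)C)cc2)O1 | intermediate
24 | (2S)-8-methyl-6-(3-methylbut-2-en-1-yl)-7-(triisopropylsilyloxy)-2-[4-(triisopropylsilyloxy)phenyl]-2,3-dihydro-4H-chromene-4,5(4aH)-dione | CC(C)=CCC1=C(O[Si](C(C)C)(C(C)C)C(C)C)C(C)=C2O[C@H](c3ccc(O[Si](C(C)C)(C(C)C)C(C)C)cc3)CC(=O)C2C1=O | intermediate
25 | (2S)-5-hydroxy-8-methyl-6-(3-methylbut-2-en-1-yl)-7-(triisopropylsilyloxy)-2-[4-(triisopropylsilyloxy)phenyl]chroman-4-one | CC(C)=CCc1c(O[Si](C(C)C)(C(C)C)C(C)C)c(C)c2c(c1O)C(=O)C[C@@H](c1ccc(O[Si](C(C)C)(C(C)C)C(C)C)cc1)O2 | intermediate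
26 | (2S)-5,7-dihydroxy-2-(4-hydroxyphenyl)-8-methyl-6-(3-methylbut-2-en-1-yl)chroman-4-one | CC(C)=CCc1c(O)c(C)c2c(c1O)C(=O)C[C@@H](c1ccc(O)cc1)O2 | target

Total step count: 12. Longest linear sequence: 10 (steps 1 to 7, 9, 11, 12).

Steps most likely to fail

Step 11. Three processes may interfere:
- Hydrogen may migrate from the methyl group to the carbene centre in competition with the Wolff shift.
- The (2+2) union of a disubstituted ketene with an internal alkyne may be slow enough for the ketene to dimerise or be quenched.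
- The electron-poor vinyl arm may be reluctant to enter the six-electron closure.

The fallback uses only known flavonoid chemistry: ring A is bought rather than built. It sets out from 1 and rejoins the route at 26. Compound 1 is protected with MOMCl and i-Pr2NEt as 4-(methoxymethoxy)benzaldehyde F1. Purchased 1-(2,4,6-trihydroxy-3-methylphenyl)ethanone F2 is treated with two equivalents of MOMCl and K2CO3 in acetone. The hydroxyl wedged between acetyl and methyl is the most hindered and stays chelated, so 1-[2-hydroxy-4,6-bis(methoxymethoxy)-3-methylphenyl]ethanone F3 should result. Claisen–Schmidt condensation of F1 with F3 (KOH, EtOH) should give (E)-1-[2-hydroxy-4,6-bis(methoxymethoxy)-3-methylphenyl]-3-[4-(methoxymethoxy)phenyl]prop-2-en-1-one F4. Its single free phenol closes ring C by oxa-Michael addition (NaOAc, EtOH, reflux), which fixes methyl at C8 in racemic 5,7-bis(methoxymethoxy)-2-[4-(methoxymethoxy)phenyl]-8-methylchroman-4-one F5. HCl in MeOH removes the three acetals to give racemic 5,7-dihydroxy-2-(4-hydroxyphenyl)-8-methylchroman-4-one F6, in which C6 is the only open position of ring A. Friedel–Crafts prenylation with 2-methylbut-3-en-2-ol and BF3·OEt2 in dioxane gives racemic 5,7-dihydroxy-2-(4-hydroxyphenyl)-8-methyl-6-(3-methylbut-2-en-1-yl)chroman-4-one F7. Preparative HPLC on a polysaccharide chiral phase then gives 26.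

Step 9. 1,3-Dipolar cycloaddition of diazoethane across the C5=C6 bond of the pyranone, which is flanked by two carbonyl groups, may compete with C-acylation. The fallback brings in the diazo group by diazo transfer and uses no diazoalkane. It sets out from 12 by way of 15 and rejoins the route at 16. Negishi acylation of 15 with Et2Zn and Pd(PPh3)4 (THF, 0 °C) gives (2S)-6-propanoyl-2-[4-(triisopropylsilyloxy)phenyl]-2,3-dihydro-4H-pyran-4-one F8. One equivalent of LiN(SiMe3)2 at −78 °C should enolise the propanoyl CH2, which is more acidic than the CH2 next to the vinylogous-ester carbonyl. CF3CO2CH2CF3 then gives (2S)-2-[4-(triisopropylsilyloxy)phenyl]-6-(4,4,4-trifluoro-2-methyl-3-oxobutanoyl)-2,3-dihydro-4H-pyran-4-one F9, which is taken on crude. MsN3, Et3N and water in MeCN carry out the detrifluoroacetylative diazo transfer to 16.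

Step 10. The amide base or the carbenoid may abstract a proton from the doubly activated α-CH2 of the β,γ-unsaturated ester, and the alkene may then drift into conjugation, instead of addition to the carbonyl group. The fallback reaches the ynolate by oxygenation of an acetylide. It sets out from 17 and rejoins the route at 19. Reduction with i-Bu2AlH (CH2Cl2, −78 °C) gives 4-methylpent-3-enal F10, which is used at once. The first stage of the Corey–Fuchs sequence (CBr4, PPh3, CH2Cl2, 0 °C) gives 1,1-dibromo-5-methylhexa-1,4-diene F11. Two equivalents of n-BuLi (THF, −78 °C) convert it into (5-methylhex-4-en-1-yn-1-yl)lithium F12. Lithium tert-butyl peroxide, made from t-BuOOH and LiN(SiMe3)2, oxidises F12 to 19, and silylation on oxygen (TIPSOTf, −78 °C) gives 20.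

Further compounds
F1 | step 11 | 4-(methoxymethoxy)benzaldehyde | COCOc1ccc(C=O)cc1
F2 | step 11 | 1-(2,4,6-trihydroxy-3-methylphenyl)ethanone | CC(=O)c1c(O)cc(O)c(C)c1O
F3 | step 11 | 1-[2-hydroxy-4,6-bis(methoxymethoxy)-3-methylphenyl]ethanone | CC(=O)c1c(O)c(C)c(OCOC)cc1OCOC
F4 | step 11 | (E)-1-[2-hydroxy-4,6-bis(methoxymethoxy)-3-methylphenyl]-3-[4-(methoxymethoxy)phenyl]prop-2-en-1-one | COCOc1ccc(/C=C/C(=O)c2c(O)c(C)c(OCOC)cc2OCOC)cc1
F5 | step 11 | racemic 5,7-bis(methoxymethoxy)-2-[4-(methoxymethoxy)phenyl]-8-methylchroman-4-one | COCOc1ccc(C2CC(=O)c3c(OCOC)cc(OCOC)c(C)c3O2)cc1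
F6 | step 11 | racemic 5,7-dihydroxy-2-(4-hydroxyphenyl)-8-methylchroman-4-one | Cc1c(O)cc(O)c2c1OC(c1ccc(O)cc1)CC2=O
F7 | step 11 | racemic 5,7-dihydroxy-2-(4-hydroxyphenyl)-8-methyl-6-(3-methylbut-2-en-1-yl)chroman-4-one | CC(C)=CCc1c(O)c(C)c2c(c1O)C(=O)CC(c1ccc(O)cc1)O2
F8 | step 9 | (2S)-6-propanoyl-2-[4-(triisopropylsilyloxy)phenyl]-2,3-dihydro-4H-pyran-4-one | CCC(=O)C1=CC(=O)C[C@@H](c2ccc(O[Si](C(C)C)(C(C)C)C(C)C)cc2)O1
F9 | step 9 | (2S)-2-[4-(triisopropylsilyloxy)phenyl]-6-(4,4,4-trifluoro-2-methyl-3-oxobutanoyl)-2,3-dihydro-4H-pyran-4-one | CC(C(=O)C(F)(F)F)C(=O)C1=CC(=O)C[C@@H](c2ccc(O[Si](C(C)C)(C(C)C)C(C)C)cc2)O1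
F10 | step 10 | 4-methylpent-3-enal | CC(C)=CCC=O
F11 | step 10 | 1,1-dibromo-5-methylhexa-1,4-diene | CC(C)=CCC=C(Br)Br
F12 | step 10 | (5-methylhex-4-en-1-yn-1-yl)lithium | [Li]C#CCC=C(C)C
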